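**Strategy.** Ring C is made last, by a Danheiser benzannulation of a 3-substituted cyclobutenone with an enantiopure triisopropylsilyloxyalkyne. The reaction fits the 1,3-dioxygenated ring C, whose carbon C3a is flanked by the oxygen-bearing C4 and C7a and faces the chain-bearing C6 across the ring. One thermal operation forges C3a–C7a, C4–C5 and C7–C7a and delivers a phenol that already holds the C3 stereocentre and the C2 carbinol. The alkyne partner is a 3,4-diaryl-4-silyloxybut-1-ynyl silyl ether whose two stereocentres come from an Evans syn-aldol and whose ynol oxygen is installed by acetylide oxidation. Desilylation, acid-mediated closure to the trans-dihydrobenzofuran and demethylation complete the synthesis.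

Key step: step 10

Remark: atom labels (O1, C2, C3, C3a, C4–C7, C7a) follow the 2,3-dihydro-1-benzofuran core of the target, and ring C is its benzo ring. (R)-4-Benzyloxazolidin-2-one and 4-(4-methoxyphenyl)but-1-yne are taken as purchased. The two ring C hydroxyls of 25 are homotopic, so closure on either gives the same compound. Any C3 epimer formed before step 12 is a diastereomer that chromatography should remove.

**Step 1**
Reactants: 1 (3,5-dimethoxyphenyl)acetic acid; 2 (R)-4-benzyloxazolidin-2-one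
Product: 4 (R)-4-benzyl-3-[(3,5-dimethoxyphenyl)acetyl]oxazolidin-2-one, via mixed pivalic anhydride 3 (not isolated)
Conditions: PivCl, Et3N, THF, −20 °C; then LiCl, 2, −20 °C → rt
Reagents that add atoms: none
Why: N-acylation of the oxazolidinone through the mixed pivalic anhydride with LiCl assistance is the standard entry to Evans imides and forms no stereocentre.

**Step 2**
Reactants: 4 (R)-4-benzyl-3-[(3,5-dimethoxyphenyl)acetyl]oxazolidin-2-one; 5 4-methoxybenzaldehyde
Product: 7 (R)-4-benzyl-3-[(2R,3R)-2-(3,5-dimethoxyphenyl)-3-hydroxy-3-(4-methoxyphenyl)propanoyl]oxazolidin-2-one, via boron enolate 6 (not isolated)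
Conditions: n-Bu2BOTf, i-Pr2NEt, CH2Cl2, −78 → 0 °C; 5, −78 → 0 °C; then pH 7 buffer, MeOH, 30% H2O2, 0 °C
Reagents that add atoms: none
Why: Evans syn-aldol: the (Z)-boron enolate 6 reacts through a Zimmerman–Traxler chair in which the benzyl group of the (R)-auxiliary shields one enolate face, which should set the aryl-bearing carbon (future C3) and the carbinol as the (2R,3R) syn pair.

**Step 3**
Reactants: 7 (R)-4-benzyl-3-[(2R,3R)-2-(3,5-dimethoxyphenyl)-3-hydroxy-3-(4-methoxyphenyl)propanoyl]oxazolidin-2-one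
Product: 8 (R)-4-benzyl-3-[(2R,3R)-3-(tert-butyldimethylsilyloxy)-2-(3,5-dimethoxyphenyl)-3-(4-methoxyphenyl)propanoyl]oxazolidin-2-one
Conditions: TBSOTf, 2,6-lutidine, CH2Cl2, −78 → 0 °C
Reagents that add atoms: tert-butyldimethylsilyl trifluoromethanesulfonate, CC(C)(C)[Si](C)(C)OS(=O)(=O)C(F)(F)F
Why: Silyl triflate silylation of a hindered secondary alcohol; it blocks retro-aldol cleavage and masks the carbinol for the hydride, oxidation and organolithium steps that follow.

**Step 4**
Reactants: 8 (R)-4-benzyl-3-[(2R,3R)-3-(tert-butyldimethylsilyloxy)-2-(3,5-dimethoxyphenyl)-3-(4-methoxyphenyl)propanoyl]oxazolidin-2-one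
Product: 9 (2S,3R)-3-(tert-butyldimethylsilyloxy)-2-(3,5-dimethoxyphenyl)-3-(4-methoxyphenyl)propan-1-ol
Conditions: LiBH4, MeOH (1 equiv), THF, 0 °C
Reagents that add atoms: none
Why: Reductive removal of the Evans auxiliary by hydride attack at the exocyclic carbonyl proceeds without enolisation, so the α-aryl centre is kept (the descriptor changes only through CIP priorities).

**Step 5**
Reactants: 9 (2S,3R)-3-(tert-butyldimethylsilyloxy)-2-(3,5-dimethoxyphenyl)-3-(4-methoxyphenyl)propan-1-ol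
Product: 10 (2R,3R)-3-(tert-butyldimethylsilyloxy)-2-(3,5-dimethoxyphenyl)-3-(4-methoxyphenyl)propanal
Conditions: Dess–Martin periodinane, NaHCO3, CH2Cl2, 0 °C → rt; used crude at once
Reagents that add atoms: none
Why: Dess–Martin oxidation under bicarbonate buffer is fast and near neutral, which should spare the enolisable α-aryl aldehyde from epimerisation and from β-elimination of silanol.

**Step 6**
Reactants: 10 (2R,3R)-3-(tert-butyldimethylsilyloxy)-2-(3,5-dimethoxyphenyl)-3-(4-methoxyphenyl)propanal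
Product: 11 (3R,4R)-1,1-dibromo-4-(tert-butyldimethylsilyloxy)-3-(3,5-dimethoxyphenyl)-4-(4-methoxyphenyl)but-1-ene
Conditions: CBr4, PPh3, 2,6-lutidine, CH2Cl2, 0 °C (ylide preformed)
Reagents that add atoms: carbon tetrabromide, BrC(Br)(Br)Br
Why: Ramirez dibromo-olefination (first stage of the Corey–Fuchs sequence) is a non-basic Wittig-type reaction, and lutidine buffers HBr so that the acid-labile p-methoxybenzylic silyl ether and the α-centre survive.

**Step 7**
Reactants: 11 (3R,4R)-1,1-dibromo-4-(tert-butyldimethylsilyloxy)-3-(3,5-dimethoxyphenyl)-4-(4-methoxyphenyl)but-1-ene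
Product: 14 (3S,4R)-4-(tert-butyldimethylsilyloxy)-3-(3,5-dimethoxyphenyl)-4-(4-methoxyphenyl)-1-(triisopropylsilyloxy)but-1-yne, via lithium acetylide 12 (not isolated), via lithium ynolate 13 (not isolated)
Conditions: n-BuLi (2.05 equiv), THF, −78 °C; then t-BuOOLi (1.5 equiv, premixed from t-BuOOH and LiHMDS in THF at −78 °C) by cannula, −78 → 0 °C; then TIPSOTf, −78 → 0 °C; pentane, filtration, Et3N-deactivated silica
Reagents that add atoms: tert-butyl hydroperoxide (as its lithium salt; supplies the ynol oxygen), CC(C)(C)OO; triisopropylsilyl trifluoromethanesulfonate, CC(C)[Si](OS(=O)(=O)C(F)(F)F)(C(C)C)C(C)C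
Why: The second stage of the Corey–Fuchs alkyne synthesis (bromine–lithium exchange, Fritsch–Buttenberg–Wiechell hydride shift, deprotonation of the nascent alkyne) gives lithium acetylide 12 at −78 °C without metalating the propargylic benzylic C–H, oxygen transfer from lithium tert-butyl peroxide to the acetylide (Julia ynolate synthesis) gives ynolate 13, and the silyl triflate caps it on oxygen, so the acetylide is generated once and C3 is never part of an enolisable carbonyl compound.

**Step 8**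
Reactants: 15 4-(4-methoxyphenyl)but-1-yne; 16 trichloroacetyl chloride
Product: 18 4,4-dichloro-3-[2-(4-methoxyphenyl)ethyl]cyclobut-2-en-1-one, via dichloroketene 17 (not isolated)
Conditions: Zn(Cu) couple, Et2O/DME, rt, slow addition of 16
Reagents that add atoms: none
Why: [2+2] cycloaddition of dichloroketene made in the flask with a terminal alkyne, whose unsubstituted carbon bonds to the ketene carbonyl carbon, gives the 3-substituted 4,4-dichlorocyclobutenone.

**Step 9**
Reactants: 18 4,4-dichloro-3-[2-(4-methoxyphenyl)ethyl]cyclobut-2-en-1-one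
Product: 19 3-[2-(4-methoxyphenyl)ethyl]cyclobut-2-en-1-one
Conditions: Zn dust, TMEDA, AcOH, EtOH, 0 °C → rt
Reagents that add atoms: none
Why: Buffered zinc/acetic acid reductive dechlorination is the standard conversion of 4,4-dichlorocyclobutenones into 3-substituted cyclobutenones without ring cleavage.

**Step 10**
Reactants: 14 (3S,4R)-4-(tert-butyldimethylsilyloxy)-3-(3,5-dimethoxyphenyl)-4-(4-methoxyphenyl)-1-(triisopropylsilyloxy)but-1-yne; 19 3-[2-(4-methoxyphenyl)ethyl]cyclobut-2-en-1-one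
Product: 24 2-[(1S,2R)-2-(tert-butyldimethylsilyloxy)-1-(3,5-dimethoxyphenyl)-2-(4-methoxyphenyl)ethyl]-5-[2-(4-methoxyphenyl)ethyl]-3-(triisopropylsilyloxy)phenol, via vinylketene 20 (not isolated), via vinylcyclobutenone 21 (not isolated), via dienylketene 22 (not isolated), via cyclohexadienone 23 (not isolated)
Conditions: PhMe (0.5 M), 80 °C then 110 °C, argon; 14 in slight excess
Reagents that add atoms: none
Why: Danheiser benzannulation: thermal four-electron electrocyclic opening of 19 gives vinylketene 20, whose carbonyl carbon (future C7a) is attacked by the oxygen-free alkyne carbon of 14 (future C3a) in a [2+2] cycloaddition that also joins the oxygenated alkyne carbon (C4) to the ketene α-carbon (C5), giving 21. A second four-electron opening leads to dienylketene 22, and ring C closes by six-electron electrocyclisation (C7–C7a) to dienone 23, which tautomerises to the phenol. The closest known reaction type is the benzannulation of 3-alkylcyclobutenones with α-branched trialkylsilyloxyalkynes to 2,5-disubstituted resorcinol monosilyl ethers. No stereocentre is created: C3 (S) and the carbinol come in from 14 and are inert under neutral thermal conditions. The selectivity needed is regiochemical and is fixed by the polarisation of the ynol ether, which places C3a between the free C7a hydroxyl and the silylated C4 oxygen and the side chain of 19 para to C3a at C6.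

**Step 11**
Reactants: 24 2-[(1S,2R)-2-(tert-butyldimethylsilyloxy)-1-(3,5-dimethoxyphenyl)-2-(4-methoxyphenyl)ethyl]-5-[2-(4-methoxyphenyl)ethyl]-3-(triisopropylsilyloxy)phenol
Product: 25 2-[(1S,2R)-1-(3,5-dimethoxyphenyl)-2-hydroxy-2-(4-methoxyphenyl)ethyl]-5-[2-(4-methoxyphenyl)ethyl]benzene-1,3-diol
Conditions: TBAF, THF, 0 °C → rt; aq. NH4Cl
Reagents that add atoms: none
Why: Fluoride desilylation cleaves the aryl triisopropylsilyl ether and the benzylic tert-butyldimethylsilyl ether, freeing both ring C hydroxyls and the carbinol without touching C3.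

**Step 12**
Reactants: 25 2-[(1S,2R)-1-(3,5-dimethoxyphenyl)-2-hydroxy-2-(4-methoxyphenyl)ethyl]-5-[2-(4-methoxyphenyl)ethyl]benzene-1,3-diol
Product: 27 (2S,3S)-3-(3,5-dimethoxyphenyl)-2-(4-methoxyphenyl)-6-[2-(4-methoxyphenyl)ethyl]-2,3-dihydro-1-benzofuran-4-ol, via benzylic cation 26 (not isolated)
Conditions: TsOH·H2O (10 mol %), CH2Cl2, 0 °C → rt
Reagents that add atoms: none
Why: Acid-catalysed dehydrative cycloetherification: the p-methoxybenzylic alcohol ionises to cation 26, a ring C hydroxyl traps it in a five-membered closure anti to the C3 aryl group, and reversibility of the benzylic C–O bond funnels material to the more stable 2,3-trans isomer, so C2 (S) is controlled by C3.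

**Step 13**
Reactants: 27 (2S,3S)-3-(3,5-dimethoxyphenyl)-2-(4-methoxyphenyl)-6-[2-(4-methoxyphenyl)ethyl]-2,3-dihydro-1-benzofuran-4-ol
Product: 28 5-{(2S,3S)-4-hydroxy-2-(4-hydroxyphenyl)-6-[2-(4-hydroxyphenyl)ethyl]-2,3-dihydro-1-benzofuran-3-yl}benzene-1,3-diol (CNP0315602.1)
Conditions: BBr3 (excess), CH2Cl2, −78 °C → rt; then H2O, 0 °C
Reagents that add atoms: none
Why: Boron tribromide cleavage of the four aryl methyl ethers (global demethylation); any Lewis acid opening of the benzylic C2–O1 bond should reclose to the same trans isomer, and C3 bears no leaving group.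

**Compound list**

1 | (3,5-dimethoxyphenyl)acetic acid | COc1cc(CC(=O)O)cc(OC)c1 | starting material
2 | (R)-4-benzyloxazolidin-2-one | O=C1N[C@H](Cc2ccccc2)CO1 | starting material
3 | (3,5-dimethoxyphenyl)acetic pivalic anhydride | COc1cc(CC(=O)OC(=O)C(C)(C)C)cc(OC)c1 | intermediate (not isolated)
4 | (R)-4-benzyl-3-[(3,5-dimethoxyphenyl)acetyl]oxazolidin-2-one | O=C1OC[C@@H](Cc2ccccc2)N1C(=O)Cc1cc(OC)cc(OC)c1 | intermediate
5 | 4-methoxybenzaldehyde | COc1ccc(C=O)cc1 | starting material
6 | (Z)-dibutylboron enolate of 4 | CCCCB(CCCC)O/C(=C\c1cc(OC)cc(OC)c1)N1[C@H](Cc2ccccc2)COC1=O | intermediate (not isolated)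
7 | (R)-4-benzyl-3-[(2R,3R)-2-(3,5-dimethoxyphenyl)-3-hydroxy-3-(4-methoxyphenyl)propanoyl]oxazolidin-2-one | O=C1OC[C@@H](Cc2ccccc2)N1C(=O)[C@H](c1cc(OC)cc(OC)c1)[C@@H](O)c1ccc(OC)cc1 | intermediate
8 | (R)-4-benzyl-3-[(2R,3R)-3-(tert-butyldimethylsilyloxy)-2-(3,5-dimethoxyphenyl)-3-(4-methoxyphenyl)propanoyl]oxazolidin-2-one | O=C1OC[C@@H](Cc2ccccc2)N1C(=O)[C@H](c1cc(OC)cc(OC)c1)[C@@H](O[Si](C)(C)C(C)(C)C)c1ccc(OC)cc1 | intermediate
9 | (2S,3R)-3-(tert-butyldimethylsilyloxy)-2-(3,5-dimethoxyphenyl)-3-(4-methoxyphenyl)propan-1-ol | OC[C@H](c1cc(OC)cc(OC)c1)[C@@H](O[Si](C)(C)C(C)(C)C)c1ccc(OC)cc1 | intermediate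
10 | (2R,3R)-3-(tert-butyldimethylsilyloxy)-2-(3,5-dimethoxyphenyl)-3-(4-methoxyphenyl)propanal | O=C[C@H](c1cc(OC)cc(OC)c1)[C@@H](O[Si](C)(C)C(C)(C)C)c1ccc(OC)cc1 | intermediate
11 | (3R,4R)-1,1-dibromo-4-(tert-butyldimethylsilyloxy)-3-(3,5-dimethoxyphenyl)-4-(4-methoxyphenyl)but-1-ene | BrC(Br)=C[C@H](c1cc(OC)cc(OC)c1)[C@@H](O[Si](C)(C)C(C)(C)C)c1ccc(OC)cc1 | intermediate
12 | lithium acetylide from 11: C1-lithiated 4-(tert-butyldimethylsilyloxy)-3-(3,5-dimethoxyphenyl)-4-(4-methoxyphenyl)but-1-yne, both stereocentres as in 11 | [Li]C#C[C@H](c1cc(OC)cc(OC)c1)[C@@H](O[Si](C)(C)C(C)(C)C)c1ccc(OC)cc1 | intermediate (not isolated)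
13 | lithium (3S,4R)-4-(tert-butyldimethylsilyloxy)-3-(3,5-dimethoxyphenyl)-4-(4-methoxyphenyl)but-1-yn-1-olate | [Li]OC#C[C@H](c1cc(OC)cc(OC)c1)[C@@H](O[Si](C)(C)C(C)(C)C)c1ccc(OC)cc1 | intermediate (not isolated)
14 | (3S,4R)-4-(tert-butyldimethylsilyloxy)-3-(3,5-dimethoxyphenyl)-4-(4-methoxyphenyl)-1-(triisopropylsilyloxy)but-1-yne | CC(C)[Si](OC#C[C@H](c1cc(OC)cc(OC)c1)[C@@H](O[Si](C)(C)C(C)(C)C)c1ccc(OC)cc1)(C(C)C)C(C)C | intermediate
15 | 4-(4-methoxyphenyl)but-1-yne | C#CCCc1ccc(OC)cc1 | starting material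
16 | trichloroacetyl chloride | ClC(Cl)(Cl)C(Cl)=O | starting material
17 | dichloroketene | O=C=C(Cl)Cl | intermediate (not isolated)
18 | 4,4-dichloro-3-[2-(4-methoxyphenyl)ethyl]cyclobut-2-en-1-one | O=C1C=C(CCc2ccc(OC)cc2)C1(Cl)Cl | intermediate
19 | 3-[2-(4-methoxyphenyl)ethyl]cyclobut-2-en-1-one | O=C1C=C(CCc2ccc(OC)cc2)C1 | intermediate
20 | 5-(4-methoxyphenyl)-3-methylidenepent-1-en-1-one (vinylketene) | O=C=CC(=C)CCc1ccc(OC)cc1 | intermediate (not isolated)
21 | 2-[(1S,2R)-2-(tert-butyldimethylsilyloxy)-1-(3,5-dimethoxyphenyl)-2-(4-methoxyphenyl)ethyl]-4-[4-(4-methoxyphenyl)but-1-en-2-yl]-3-(triisopropylsilyloxy)cyclobut-2-en-1-one (both epimers at ring C4) | O=C1C([C@H](c2cc(OC)cc(OC)c2)[C@@H](O[Si](C)(C)C(C)(C)C)c2ccc(OC)cc2)=C(O[Si](C(C)C)(C(C)C)C(C)C)C1C(=C)CCc1ccc(OC)cc1 | intermediate (not isolated)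
22 | (3E)-2-[(1S,2R)-2-(tert-butyldimethylsilyloxy)-1-(3,5-dimethoxyphenyl)-2-(4-methoxyphenyl)ethyl]-5-[2-(4-methoxyphenyl)ethyl]-3-(triisopropylsilyloxy)hexa-1,3,5-trien-1-one (dienylketene) | O=C=C([C@H](c1cc(OC)cc(OC)c1)[C@@H](O[Si](C)(C)C(C)(C)C)c1ccc(OC)cc1)/C(O[Si](C(C)C)(C(C)C)C(C)C)=C\C(=C)CCc1ccc(OC)cc1 | intermediate (not isolated)
23 | 2-[(1S,2R)-2-(tert-butyldimethylsilyloxy)-1-(3,5-dimethoxyphenyl)-2-(4-methoxyphenyl)ethyl]-5-[2-(4-methoxyphenyl)ethyl]-3-(triisopropylsilyloxy)cyclohexa-2,4-dien-1-one | O=C1CC(CCc2ccc(OC)cc2)=CC(O[Si](C(C)C)(C(C)C)C(C)C)=C1[C@H](c1cc(OC)cc(OC)c1)[C@@H](O[Si](C)(C)C(C)(C)C)c1ccc(OC)cc1 | intermediate (not isolated)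
24 | 2-[(1S,2R)-2-(tert-butyldimethylsilyloxy)-1-(3,5-dimethoxyphenyl)-2-(4-methoxyphenyl)ethyl]-5-[2-(4-methoxyphenyl)ethyl]-3-(triisopropylsilyloxy)phenol | CC(C)(C)[Si](C)(C)O[C@@H](c1ccc(OC)cc1)[C@H](c1c(O)cc(CCc2ccc(OC)cc2)cc1O[Si](C(C)C)(C(C)C)C(C)C)c1cc(OC)cc(OC)c1 | intermediate
25 | 2-[(1S,2R)-1-(3,5-dimethoxyphenyl)-2-hydroxy-2-(4-methoxyphenyl)ethyl]-5-[2-(4-methoxyphenyl)ethyl]benzene-1,3-diol | O[C@@H](c1ccc(OC)cc1)[C@H](c1c(O)cc(CCc2ccc(OC)cc2)cc1O)c1cc(OC)cc(OC)c1 | intermediate
26 | (2S)-2-{2,6-dihydroxy-4-[2-(4-methoxyphenyl)ethyl]phenyl}-2-(3,5-dimethoxyphenyl)-1-(4-methoxyphenyl)ethylium (anisyl-stabilised benzylic cation) | COc1ccc([CH+][C@@H](c2cc(OC)cc(OC)c2)c2c(O)cc(CCc3ccc(OC)cc3)cc2O)cc1 | intermediate (not isolated)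
27 | (2S,3S)-3-(3,5-dimethoxyphenyl)-2-(4-methoxyphenyl)-6-[2-(4-methoxyphenyl)ethyl]-2,3-dihydro-1-benzofuran-4-ol | COc1ccc(CCc2cc(O)c3c(c2)O[C@H](c2ccc(OC)cc2)[C@H]3c2cc(OC)cc(OC)c2)cc1 | intermediate
28 | 5-{(2S,3S)-4-hydroxy-2-(4-hydroxyphenyl)-6-[2-(4-hydroxyphenyl)ethyl]-2,3-dihydro-1-benzofuran-3-yl}benzene-1,3-diol | Oc1ccc(CCc2cc(O)c3c(c2)O[C@H](c2ccc(O)cc2)[C@H]3c2cc(O)cc(O)c2)cc1 | target

**Step count.** Total: 13 steps. Longest linear sequence: 11 steps (steps 1–7 and 10–13); steps 8–9 form the second branch.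

**Steps most likely to fail**

1. **Step 10.** At 80–110 °C the capture of vinylketene 20 by the hindered, α-branched alkyne may be outrun by ketene oligomerisation and by acylation of the product phenol by 20. The fallback generates the same ketene at room temperature by a photochemical Wolff rearrangement, so that 21 is formed before any phenol exists; it sets out from 15 and returns at 24. Alkyne 15 is bromoborated with B-bromo-9-borabicyclo[3.3.1]nonane and protonolysed with AcOH to 2-bromo-4-(4-methoxyphenyl)but-1-ene F1. Bromine–lithium exchange (t-BuLi, −78 °C) and acylation with N-methoxy-N-methylacetamide should give 5-(4-methoxyphenyl)-3-methylidenepentan-2-one F2. Its lithium enolate (LiHMDS) is trifluoroacetylated with 2,2,2-trifluoroethyl trifluoroacetate to 1,1,1-trifluoro-7-(4-methoxyphenyl)-5-methylideneheptane-2,4-dione F3, and deacylative diazo transfer (MsN3, Et3N, H2O, MeCN) should give 1-diazo-5-(4-methoxyphenyl)-3-methylidenepentan-2-one F4. Irradiation of F4 in the presence of 14 at 20 °C gives 20, which 14 traps as 21; gentle heating then carries 21 through 22 and 23 to 24.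

2. **Step 7.** Oxygen transfer to the hindered acetylide may stay incomplete, the 1-bromobutane left from the exchange may consume peroxide, or metalation at the propargylic benzylic C3–H may compete and lead to allene formation and loss of configuration. The fallback is a Kowalski ester homologation, which never forms the acetylide; it sets out from 8 and returns at 13, which is silylated to 14 as in step 7. Imide 8 is transesterified with MeOMgBr in MeOH at 0 °C, releasing 2, to methyl (2R,3R)-3-(tert-butyldimethylsilyloxy)-2-(3,5-dimethoxyphenyl)-3-(4-methoxyphenyl)propanoate F5. Addition of LiCHBr2 (CH2Br2, lithium 2,2,6,6-tetramethylpiperidide, −78 °C) and loss of methoxide give (3R,4R)-1,1-dibromo-4-(tert-butyldimethylsilyloxy)-3-(3,5-dimethoxyphenyl)-4-(4-methoxyphenyl)butan-2-one F6, held as its lithium enolate (LiHMDS; not isolated). Bromine–lithium exchange with n-BuLi then triggers the 1,2-shift to ynolate 13. Enolisation of the α-aryl ester is the hazard of this path; any C3 epimer would be a diastereomer and would be separated at 14.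

3. **Step 13.** The Lewis acid may open the C2–O1 bond and lose the benzylic cation irreversibly (retained bromide, intermolecular Friedel–Crafts alkylation of the electron-rich rings), or ether cleavage may stay incomplete. The fallback reverses the order, so that ring closure is the last event and occurs near neutrality; it sets out from 25 and returns at 28. Triol 25 is treated with BBr3 (CH2Cl2, −78 °C → rt), which converts the carbinol into the benzylic bromide and cleaves the four methyl ethers. Aqueous work-up liberates 2-[(1S)-2-bromo-1-(3,5-dihydroxyphenyl)-2-(4-hydroxyphenyl)ethyl]-5-[2-(4-hydroxyphenyl)ethyl]benzene-1,3-diol F7 (both epimers at the bromide carbon, not isolated). Stirring with aqueous NaHCO3 in THF removes HBr to give the p-quinone methide 4-[(2S)-2-{2,6-dihydroxy-4-[2-(4-hydroxyphenyl)ethyl]phenyl}-2-(3,5-dihydroxyphenyl)ethylidene]cyclohexa-2,5-dien-1-one F8. Intramolecular oxa-Michael addition of a ring C hydroxyl, anti to the C3 aryl group, should close the trans ring of 28.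

**Further compounds**

F1 | step 10 | 2-bromo-4-(4-methoxyphenyl)but-1-ene | C=C(Br)CCc1ccc(OC)cc1
F2 | step 10 | 5-(4-methoxyphenyl)-3-methylidenepentan-2-one | CC(=O)C(=C)CCc1ccc(OC)cc1
F3 | step 10 | 1,1,1-trifluoro-7-(4-methoxyphenyl)-5-methylideneheptane-2,4-dione | O=C(CC(=O)C(=C)CCc1ccc(OC)cc1)C(F)(F)F
F4 | step 10 | 1-diazo-5-(4-methoxyphenyl)-3-methylidenepentan-2-one | [N-]=[N+]=CC(=O)C(=C)CCc1ccc(OC)cc1
F5 | step 7 | methyl (2R,3R)-3-(tert-butyldimethylsilyloxy)-2-(3,5-dimethoxyphenyl)-3-(4-methoxyphenyl)propanoate | COC(=O)[C@H](c1cc(OC)cc(OC)c1)[C@@H](O[Si](C)(C)C(C)(C)C)c1ccc(OC)cc1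
F6 | step 7 | (3R,4R)-1,1-dibromo-4-(tert-butyldimethylsilyloxy)-3-(3,5-dimethoxyphenyl)-4-(4-methoxyphenyl)butan-2-one | BrC(Br)C(=O)[C@H](c1cc(OC)cc(OC)c1)[C@@H](O[Si](C)(C)C(C)(C)C)c1ccc(OC)cc1
F7 | step 13 | 2-[(1S)-2-bromo-1-(3,5-dihydroxyphenyl)-2-(4-hydroxyphenyl)ethyl]-5-[2-(4-hydroxyphenyl)ethyl]benzene-1,3-diol | Oc1ccc(CCc2cc(O)c([C@H](c3cc(O)cc(O)c3)C(Br)c3ccc(O)cc3)c(O)c2)cc1
F8 | step 13 | 4-[(2S)-2-{2,6-dihydroxy-4-[2-(4-hydroxyphenyl)ethyl]phenyl}-2-(3,5-dihydroxyphenyl)ethylidene]cyclohexa-2,5-dien-1-one | O=C1C=CC(=C[C@@H](c2cc(O)cc(O)c2)c2c(O)cc(CCc3ccc(O)cc3)cc2O)C=C1
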